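**Retrosynthetic overview**

1. 27 ⇒ 25 + angelic acid 26 (C3–O acylation last) ⇒ 23 (allylic oxidation at C11, the α-pinene-to-verbenone transform) ⇒ 20 (radical removal of the C7 oxygen) ⇒ 16 + epoxy acid 19 (from tiglyl alcohol 17).
2. 16 ⇒ 15 (Evans–Tishchenko: C3–OH sets C5 and is acetylated) ⇒ open-chain acid 10 in one flask: a vinylketene–alkene [2+2] closes the cyclobutane and the six-membered ring together, then a Mukaiyama aldol forms C6–C7 and closes the seven-membered ring.
3. Enabling feature: C7 is the one-carbon bridge of the bicyclo[3.1.1]heptene (cyclobutane C1–C2–C8–C7) that lies between the bridgeheads C1 and C8 and carries only H, so it can be the carbonyl of a strained, non-enolisable cyclobutanone; C6 (CMe2) is α to the oxygenated C5, so it can be an enolate carbon; the C3–C6 chain hangs from C2 on the cyclobutane face anti to the C9–C11 bridge, the only face from which the seven-membered ring can close.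
4. 10 ⇐ geranyl acetate 1 (oxidation of the terminal E-methyl) + 3-methylbut-3-en-2-one 4, joined by an asymmetric boron aldol that sets the one stereocentre (8R of 10 = C3 of the tricycle) from which all others are relayed.
5. Ring order: four- and six-membered rings together, then the seven-membered ring.

Key step: step 7

Numbering remark: tricycles carry the locants of tricyclo[5.4.0.0^{2,8}]undecane (C1, C8 bridgeheads; C2 quaternary C–Me; C3 CH–O; C4 CH2; C5 CH–O; C6 CMe2; C7 cyclobutane CH; C9=C10 with Me on C9; C11 ketone); C1–C11 of the open-chain compounds become tricycle C7, C8, C9, C10, C11, C1, C2, C3, C4, C5, C6. The target SMILES is read as the Z (angelic) ester at C3–O and the (2S,3R)-epoxide with cis ring methyls (a tiglate epoxide) at C5–O.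

**Route**

Step 1
Reactants: 1 geranyl acetate
Product: 2 (2E,6E)-8-hydroxy-3,7-dimethylocta-2,6-dien-1-yl acetate
Conditions: SeO2 (0.1 equiv), t-BuOOH (3 equiv), salicylic acid (0.1 equiv), CH2Cl2, rt
Reagents that add atoms: tert-butyl hydroperoxide CC(C)(C)OO
Why: The SeO2/t-BuOOH allylic (Riley) oxidation, an ene reaction followed by a [2,3]-shift, should hydroxylate only the E-methyl group of the electron-rich terminal alkene, the alkene next to the acetate being deactivated; no stereocentre is formed and both E double bonds are kept.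

Step 2
Reactants: 2 (2E,6E)-8-hydroxy-3,7-dimethylocta-2,6-dien-1-yl acetate
Product: 3 (2E,6E)-3,7-dimethyl-8-oxoocta-2,6-dien-1-yl acetate
Conditions: MnO2 (15 equiv), CH2Cl2, rt
Reagents that add atoms: none
Why: MnO2 oxidises the primary allylic alcohol to the E-enal without touching the acetate or the alkene geometry.

Step 3
Reactants: 3 (2E,6E)-3,7-dimethyl-8-oxoocta-2,6-dien-1-yl acetate; 4 3-methylbut-3-en-2-one
Product: 5 (2E,6E,8R)-8-hydroxy-3,7,11-trimethyl-10-oxododeca-2,6,11-trien-1-yl acetate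
Conditions: 4, (−)-Ipc2BCl, Et3N, Et2O, −78 to 0 °C; then 3, −78 to −20 °C; H2O2, pH 7 buffer, MeOH, 0 °C
Reagents that add atoms: none
Why: In this diisopinocampheylboron-mediated asymmetric aldol the ketone can enolise only at its methyl group (the other α-carbon is sp2) and the chiral ligands on boron steer the enol borinate to one face of the enal in a cyclic transition state, the reagent antipode being the one that adds to the Re face and gives the 8R carbinol (if the sense proves opposite, the (+)-reagent is used).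

Step 4
Reactants: 5 (2E,6E,8R)-8-hydroxy-3,7,11-trimethyl-10-oxododeca-2,6,11-trien-1-yl acetate
Product: 6 (2E,6E,8R)-1,8-dihydroxy-3,7,11-trimethyldodeca-2,6,11-trien-10-one
Conditions: Novozym 435 (immobilised Candida antarctica lipase B), n-BuOH (5 equiv), MTBE, 30 °C
Reagents that add atoms: none
Why: Lipase-catalysed transesterification removes the unhindered primary allylic acetate at neutral pH, which avoids the retro-aldol, elimination, oxa-Michael and alkoxide conjugate-addition pathways that basic methanolysis would open in this β-hydroxy isopropenyl ketone; the stereocentre is untouched.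

Step 5
Reactants: 6 (2E,6E,8R)-1,8-dihydroxy-3,7,11-trimethyldodeca-2,6,11-trien-10-one
Product: 8 (2E,6E,8R)-8-hydroxy-3,7,11-trimethyl-10-oxododeca-2,6,11-trienoic acid, via enal 7 (not isolated)
Conditions: TEMPO (0.1 equiv), PhI(OAc)2 (1.1 equiv), CH2Cl2, rt; then t-BuOH–H2O, NaClO2, NaH2PO4, 2-methyl-2-butene, 0 °C to rt
Reagents that add atoms: sodium chlorite [Na+].[O-]Cl=O
Why: The oxoammonium oxidation is selective for the primary over the secondary allylic alcohol, and the buffered Pinnick oxidation of the resulting E-enal with a chlorine scavenger should give the E-enoic acid without touching the alkenes, the enone or the carbinol centre.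

Step 6
Reactants: 8 (2E,6E,8R)-8-hydroxy-3,7,11-trimethyl-10-oxododeca-2,6,11-trienoic acid
Product: 10 (2E,6E,8R)-3,7,11-trimethyl-8,10-bis(triethylsilyloxy)dodeca-2,6,10-trienoic acid, via silyl ester 9 (not isolated)
Conditions: Et3SiH (5 equiv), RhCl(PPh3)3 (2 mol %), toluene, 50 °C; then MeOH, pH 7 phosphate buffer, 0 °C
Reagents that add atoms: triethylsilane CC[SiH](CC)CC
Why: Rhodium-catalysed 1,4-hydrosilylation of the α-methyl vinyl ketone puts H on the terminal CH2 and silicon on oxygen, so the tetrasubstituted enol silane (no E/Z question) is formed with full regiocontrol, while the same catalyst silylates OH and CO2H dehydrogenatively and the labile silyl ester alone is then methanolysed.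

Step 7
Reactants: 10 (2E,6E,8R)-3,7,11-trimethyl-8,10-bis(triethylsilyloxy)dodeca-2,6,10-trienoic acid
Product: 15 (1S,2S,3R,7S,8R)-3,7-dihydroxy-2,6,6-trimethyl-9-methylidenetricyclo[5.4.0.0^{2,8}]undecan-5-one, via acid chloride 11 (not isolated), via vinylketene 12 (not isolated), via cyclobutanone 13 (not isolated), via silyl ether 14 (not isolated)
Conditions: 1-chloro-N,N,2-trimethylprop-1-en-1-amine (1.1 equiv), CH2Cl2, 0 °C to rt; syringe-pump addition to Et3N (3 equiv), toluene, 110 °C, high dilution; cool to −78 °C, CH2Cl2, TiCl4 (5 equiv), −78 to −30 °C; aq NaHCO3; AcOH–THF–H2O (3:1:1), rt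
Reagents that add atoms: none
Why: Proposed new method: Et3N removes HCl from acid chloride 11 through its γ-methyl group to give vinylketene 12, whose ketene carbonyl carbon (future C7) bonds to the CH end (C1) and whose α-carbon (C8) bonds to the fully substituted end (C2) of the nucleophilic E-trisubstituted alkene in a concerted, asynchronous thermal [2+2] cycloaddition, and after cooling TiCl4 activates the strained, non-enolisable cyclobutanone 13 for a Mukaiyama aldol attack by the enol silane carbon C6 that forms the C6–C7 bond. The closest known reactions are the intramolecular vinylketene–alkene [2+2] cycloaddition of terpenoid dienoyl chlorides to 7,7-disubstituted 2-methylidenebicyclo[3.1.1]heptan-6-ones under these amine conditions and the TiCl4 Mukaiyama aldol of enol silanes with ketones, which like titanium enolate aldols runs in the presence of amine hydrochlorides; new are their union in one flask and the seven-membered closure onto a bicyclo[3.1.1]heptan-6-one. The four- and six-membered rings close together in the crossed [2+2] mode over a three-atom tether, and the seven-membered ring closes by a 7-(enolendo)-exo-trig aldol through an open transition state. C1, C2 and C8 arise in the cycloaddition: suprafacial addition to the E-alkene puts the C2 methyl syn and the C3 chain anti to the C9–C11 bridge, and the absolute sense should follow from the 8R silyloxy centre of 10 (C3 of 15), whose C–CH2 bond eclipses the alkene to avoid A(1,2) strain with the C2 methyl so that the ketene adds anti to OSiEt3; C7 is fixed by the tether, which can reach the carbonyl only from the face anti to the bridge, leaving the hydroxyl where the target has H. The step needs crossed rather than fused regiochemistry (secured by the polarised trisubstituted alkene), bond formation at C6 and not at C4 (secured by the regiodefined enol silane, since a free enolate would close a five-membered ring through C4) and π-facial control (secured by the allylic stereocentre).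

Step 8
Reactants: 15 (1S,2S,3R,7S,8R)-3,7-dihydroxy-2,6,6-trimethyl-9-methylidenetricyclo[5.4.0.0^{2,8}]undecan-5-one
Product: 16 (1S,2S,3R,5R,7S,8R)-5,7-dihydroxy-2,6,6-trimethyl-9-methylidenetricyclo[5.4.0.0^{2,8}]undecan-3-yl acetate
Conditions: MeCHO (8 equiv), SmI2 (0.3 equiv), THF, −10 °C
Reagents that add atoms: acetaldehyde CC=O
Why: In the Evans–Tishchenko reduction the C3 hydroxyl forms a samarium-bound hemiacetal with acetaldehyde and delivers its hydride to the same face of the C5 ketone through a six-membered chair, which should set the 5R carbinol anti to C3–O and acetylate C3–O in the same event, so the two secondary oxygens are differentiated (the tertiary C7–OH is antiperiplanar to C5 and cannot take part).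

Step 9
Reactants: 17 (2E)-2-methylbut-2-en-1-ol
Product: 18 [(2R,3R)-2,3-dimethyloxiran-2-yl]methanol
Conditions: Ti(OiPr)4 (10 mol %), D-(−)-diethyl tartrate (12 mol %), t-BuOOH, 4 Å MS, CH2Cl2, −20 °C
Reagents that add atoms: tert-butyl hydroperoxide CC(C)(C)OO
Why: The Sharpless asymmetric epoxidation is stereospecific for the E-alkene (ring methyls end cis) and the D-(−)-tartrate selects the alkene face that gives the 2R,3R epoxy alcohol.

Step 10
Reactants: 18 [(2R,3R)-2,3-dimethyloxiran-2-yl]methanol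
Product: 19 (2S,3R)-2,3-dimethyloxirane-2-carboxylic acid
Conditions: RuCl3·xH2O (2 mol %), NaIO4 (3 equiv), CCl4–MeCN–H2O, rt
Reagents that add atoms: water O
Why: RuO4 generated from RuCl3/NaIO4 oxidises the primary alcohol through the aldehyde hydrate to the acid without opening the trisubstituted epoxide, so both centres are kept (the C2 descriptor changes to S only through the CIP priorities).

Step 11
Reactants: 16 (1S,2S,3R,5R,7S,8R)-5,7-dihydroxy-2,6,6-trimethyl-9-methylidenetricyclo[5.4.0.0^{2,8}]undecan-3-yl acetate; 19 (2S,3R)-2,3-dimethyloxirane-2-carboxylic acid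
Product: 20 (1S,2S,3R,5R,7S,8R)-3-acetoxy-7-hydroxy-2,6,6-trimethyl-9-methylidenetricyclo[5.4.0.0^{2,8}]undecan-5-yl (2S,3R)-2,3-dimethyloxirane-2-carboxylate
Conditions: 19, 2,4,6-trichlorobenzoyl chloride, Et3N, THF, rt; then 16, DMAP, toluene, 50 °C
Reagents that add atoms: none
Why: Yamaguchi esterification through the mixed anhydride should acylate the secondary C5–OH only, the tertiary C7–OH being too hindered, and no stereocentre is touched.

Step 12
Reactants: 20 (1S,2S,3R,5R,7S,8R)-3-acetoxy-7-hydroxy-2,6,6-trimethyl-9-methylidenetricyclo[5.4.0.0^{2,8}]undecan-5-yl (2S,3R)-2,3-dimethyloxirane-2-carboxylate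
Product: 21 (1S,2S,3R,5R,7S,8R)-3-acetoxy-7-[(methoxyoxalyl)oxy]-2,6,6-trimethyl-9-methylidenetricyclo[5.4.0.0^{2,8}]undecan-5-yl (2S,3R)-2,3-dimethyloxirane-2-carboxylate
Conditions: MeO2CCOCl (5 equiv), DMAP (0.5 equiv), pyridine, CH2Cl2, 0 to 40 °C
Reagents that add atoms: methyl chlorooxoacetate COC(=O)C(Cl)=O
Why: Methyl oxalyl chloride under nucleophilic catalysis is reactive enough to acylate the tertiary cyclobutanol, whose ester cannot eliminate because its β-positions are a quaternary carbon and two bridgeheads.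

Step 13
Reactants: 21 (1S,2S,3R,5R,7S,8R)-3-acetoxy-7-[(methoxyoxalyl)oxy]-2,6,6-trimethyl-9-methylidenetricyclo[5.4.0.0^{2,8}]undecan-5-yl (2S,3R)-2,3-dimethyloxirane-2-carboxylate
Product: 22 (1S,2S,3R,5R,7S,8R)-3-acetoxy-7-[(methoxyoxalyl)oxy]-2,6,6,9-tetramethyltricyclo[5.4.0.0^{2,8}]undec-9-en-5-yl (2S,3R)-2,3-dimethyloxirane-2-carboxylate
Conditions: RuHCl(CO)(PPh3)3 (5 mol %), toluene, 80 °C
Reagents that add atoms: none
Why: Ruthenium hydride addition and β-hydride elimination should move the exocyclic 1,1-disubstituted alkene to the more stable endocyclic C9=C10 position (as β-pinene goes to α-pinene), the only ring hydrogens available being on C10 because C8 is a bridgehead.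

Step 14
Reactants: 22 (1S,2S,3R,5R,7S,8R)-3-acetoxy-7-[(methoxyoxalyl)oxy]-2,6,6,9-tetramethyltricyclo[5.4.0.0^{2,8}]undec-9-en-5-yl (2S,3R)-2,3-dimethyloxirane-2-carboxylate
Product: 23 (1R,2S,3R,5R,7R,8R)-3-acetoxy-2,6,6,9-tetramethyltricyclo[5.4.0.0^{2,8}]undec-9-en-5-yl (2S,3R)-2,3-dimethyloxirane-2-carboxylate
Conditions: Bu3SnH (2 equiv), AIBN (0.2 equiv), toluene, 110 °C
Reagents that add atoms: none
Why: In this tertiary-oxalate variant of the Barton–McCombie deoxygenation, stannyl radical addition and C–O scission give the C7 cyclobutyl radical, which can take hydrogen only on its single open face because C7 holds three ring bonds, so the 7-H configuration of the target is fixed by the cage; a Dowd–Beckwith acyl shift is excluded because C5 is no longer a ketone.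

Step 15
Reactants: 23 (1R,2S,3R,5R,7R,8R)-3-acetoxy-2,6,6,9-tetramethyltricyclo[5.4.0.0^{2,8}]undec-9-en-5-yl (2S,3R)-2,3-dimethyloxirane-2-carboxylate
Product: 24 (1R,2R,3R,5R,7S,8R)-3-acetoxy-2,6,6,9-tetramethyl-11-oxotricyclo[5.4.0.0^{2,8}]undec-9-en-5-yl (2S,3R)-2,3-dimethyloxirane-2-carboxylate
Conditions: CrO3, 3,5-dimethylpyrazole (15 equiv each), CH2Cl2, −20 °C
Reagents that add atoms: chromium trioxide O=[Cr](=O)=O
Why: Allylic oxidation with the CrO3–3,5-dimethylpyrazole complex should convert the ring allylic CH2 (C11) into the enone carbonyl exactly as α-pinene gives verbenone, the other ring allylic position (C8) being a bridgehead; no stereocentre changes (descriptors at C2 and C7 change only through the CIP priorities).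

Step 16
Reactants: 24 (1R,2R,3R,5R,7S,8R)-3-acetoxy-2,6,6,9-tetramethyl-11-oxotricyclo[5.4.0.0^{2,8}]undec-9-en-5-yl (2S,3R)-2,3-dimethyloxirane-2-carboxylate
Product: 25 (1R,2R,3R,5R,7S,8R)-3-hydroxy-2,6,6,9-tetramethyl-11-oxotricyclo[5.4.0.0^{2,8}]undec-9-en-5-yl (2S,3R)-2,3-dimethyloxirane-2-carboxylate
Conditions: K2CO3 (0.3 equiv), MeOH, 0 °C
Reagents that add atoms: none
Why: Base-catalysed methanolysis should remove the acetyl group much faster than the α-quaternary epoxy ester, and the enone has no epimerisable centre because both flanking ring positions are bridgeheads.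

Step 17
Reactants: 25 (1R,2R,3R,5R,7S,8R)-3-hydroxy-2,6,6,9-tetramethyl-11-oxotricyclo[5.4.0.0^{2,8}]undec-9-en-5-yl (2S,3R)-2,3-dimethyloxirane-2-carboxylate; 26 angelic acid
Product: 27 (1R,2R,3R,5R,7S,8R)-5-{[(2S,3R)-2,3-dimethyloxirane-2-carbonyl]oxy}-2,6,6,9-tetramethyl-11-oxotricyclo[5.4.0.0^{2,8}]undec-9-en-3-yl (2Z)-2-methylbut-2-enoate
Conditions: 26, 2,4,6-trichlorobenzoyl chloride, Et3N, toluene, rt; then 25 pretreated with LiN(SiMe3)2 (1.05 equiv), THF, −78 to 0 °C
Reagents that add atoms: none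
Why: Acylation of the preformed lithium alkoxide by the mixed angelic 2,4,6-trichlorobenzoic anhydride at low temperature avoids the nucleophilic catalysts and heat that isomerise angelates to tiglates, so the Z ester should be transferred unchanged to C3–O.

**Compound list**

1 | geranyl acetate, (2E)-3,7-dimethylocta-2,6-dien-1-yl acetate | CC(=O)OC/C=C(\C)CCC=C(C)C | starting material
2 | (2E,6E)-8-hydroxy-3,7-dimethylocta-2,6-dien-1-yl acetate | CC(=O)OC/C=C(\C)CC/C=C(\C)CO | intermediate
3 | (2E,6E)-3,7-dimethyl-8-oxoocta-2,6-dien-1-yl acetate | CC(=O)OC/C=C(\C)CC/C=C(\C)C=O | intermediate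
4 | 3-methylbut-3-en-2-one | CC(=O)C(C)=C | starting material
5 | (2E,6E,8R)-8-hydroxy-3,7,11-trimethyl-10-oxododeca-2,6,11-trien-1-yl acetate | CC(=O)OC/C=C(\C)CC/C=C(\C)[C@H](O)CC(=O)C(C)=C | intermediate
6 | (2E,6E,8R)-1,8-dihydroxy-3,7,11-trimethyldodeca-2,6,11-trien-10-one | OC/C=C(\C)CC/C=C(\C)[C@H](O)CC(=O)C(C)=C | intermediate
7 | (2E,6E,8R)-8-hydroxy-3,7,11-trimethyl-10-oxododeca-2,6,11-trienal | O=C/C=C(\C)CC/C=C(\C)[C@H](O)CC(=O)C(C)=C | intermediate
8 | (2E,6E,8R)-8-hydroxy-3,7,11-trimethyl-10-oxododeca-2,6,11-trienoic acid | OC(=O)/C=C(\C)CC/C=C(\C)[C@H](O)CC(=O)C(C)=C | intermediate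
9 | triethylsilyl (2E,6E,8R)-3,7,11-trimethyl-8,10-bis(triethylsilyloxy)dodeca-2,6,10-trienoate | CC[Si](CC)(CC)OC(=O)/C=C(\C)CC/C=C(\C)[C@H](O[Si](CC)(CC)CC)CC(O[Si](CC)(CC)CC)=C(C)C | intermediate
10 | (2E,6E,8R)-3,7,11-trimethyl-8,10-bis(triethylsilyloxy)dodeca-2,6,10-trienoic acid | OC(=O)/C=C(\C)CC/C=C(\C)[C@H](O[Si](CC)(CC)CC)CC(O[Si](CC)(CC)CC)=C(C)C | intermediate
11 | (2E,6E,8R)-3,7,11-trimethyl-8,10-bis(triethylsilyloxy)dodeca-2,6,10-trienoyl chloride | ClC(=O)/C=C(\C)CC/C=C(\C)[C@H](O[Si](CC)(CC)CC)CC(O[Si](CC)(CC)CC)=C(C)C | intermediate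
12 | (6E,8R)-7,11-dimethyl-3-methylidene-8,10-bis(triethylsilyloxy)dodeca-1,6,10-trien-1-one (vinylketene) | O=C=CC(=C)CC/C=C(\C)[C@H](O[Si](CC)(CC)CC)CC(O[Si](CC)(CC)CC)=C(C)C | intermediate
13 | (1R,5S,7S)-7-methyl-2-methylidene-7-[(1R)-4-methyl-1,3-bis(triethylsilyloxy)pent-3-en-1-yl]bicyclo[3.1.1]heptan-6-one | CC(C)=C(O[Si](CC)(CC)CC)C[C@@H](O[Si](CC)(CC)CC)[C@@]1(C)[C@@H]2CCC(=C)[C@H]1C2=O | intermediate
14 | (1S,2S,3R,7S,8R)-7-hydroxy-2,6,6-trimethyl-9-methylidene-3-(triethylsilyloxy)tricyclo[5.4.0.0^{2,8}]undecan-5-one | CC[Si](CC)(CC)O[C@@H]1CC(=O)C(C)(C)[C@]2(O)[C@H]3CCC(=C)[C@@H]2[C@]31C | intermediate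
15 | (1S,2S,3R,7S,8R)-3,7-dihydroxy-2,6,6-trimethyl-9-methylidenetricyclo[5.4.0.0^{2,8}]undecan-5-one | O[C@@H]1CC(=O)C(C)(C)[C@]2(O)[C@H]3CCC(=C)[C@@H]2[C@]31C | intermediate
16 | (1S,2S,3R,5R,7S,8R)-5,7-dihydroxy-2,6,6-trimethyl-9-methylidenetricyclo[5.4.0.0^{2,8}]undecan-3-yl acetate | CC(=O)O[C@@H]1C[C@@H](O)C(C)(C)[C@]2(O)[C@H]3CCC(=C)[C@@H]2[C@]31C | intermediate
17 | (2E)-2-methylbut-2-en-1-ol (tiglyl alcohol) | C/C=C(\C)CO | starting material
18 | [(2R,3R)-2,3-dimethyloxiran-2-yl]methanol | OC[C@@]1(C)O[C@@H]1C | intermediate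
19 | (2S,3R)-2,3-dimethyloxirane-2-carboxylic acid | OC(=O)[C@@]1(C)O[C@@H]1C | intermediate
20 | (1S,2S,3R,5R,7S,8R)-3-acetoxy-7-hydroxy-2,6,6-trimethyl-9-methylidenetricyclo[5.4.0.0^{2,8}]undecan-5-yl (2S,3R)-2,3-dimethyloxirane-2-carboxylate | CC(=O)O[C@@H]1C[C@@H](OC(=O)[C@@]2(C)O[C@@H]2C)C(C)(C)[C@]2(O)[C@H]3CCC(=C)[C@@H]2[C@]31C | intermediate
21 | (1S,2S,3R,5R,7S,8R)-3-acetoxy-7-[(methoxyoxalyl)oxy]-2,6,6-trimethyl-9-methylidenetricyclo[5.4.0.0^{2,8}]undecan-5-yl (2S,3R)-2,3-dimethyloxirane-2-carboxylate | CC(=O)O[C@@H]1C[C@@H](OC(=O)[C@@]2(C)O[C@@H]2C)C(C)(C)[C@]2(OC(=O)C(=O)OC)[C@H]3CCC(=C)[C@@H]2[C@]31C | intermediate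
22 | (1S,2S,3R,5R,7S,8R)-3-acetoxy-7-[(methoxyoxalyl)oxy]-2,6,6,9-tetramethyltricyclo[5.4.0.0^{2,8}]undec-9-en-5-yl (2S,3R)-2,3-dimethyloxirane-2-carboxylate | CC(=O)O[C@@H]1C[C@@H](OC(=O)[C@@]2(C)O[C@@H]2C)C(C)(C)[C@]2(OC(=O)C(=O)OC)[C@H]3CC=C(C)[C@@H]2[C@]31C | intermediate
23 | (1R,2S,3R,5R,7R,8R)-3-acetoxy-2,6,6,9-tetramethyltricyclo[5.4.0.0^{2,8}]undec-9-en-5-yl (2S,3R)-2,3-dimethyloxirane-2-carboxylate | CC(=O)O[C@@H]1C[C@@H](OC(=O)[C@@]2(C)O[C@@H]2C)C(C)(C)[C@@H]2[C@H]3CC=C(C)[C@@H]2[C@]31C | intermediate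
24 | (1R,2R,3R,5R,7S,8R)-3-acetoxy-2,6,6,9-tetramethyl-11-oxotricyclo[5.4.0.0^{2,8}]undec-9-en-5-yl (2S,3R)-2,3-dimethyloxirane-2-carboxylate | CC(=O)O[C@@H]1C[C@@H](OC(=O)[C@@]2(C)O[C@@H]2C)C(C)(C)[C@@H]2[C@H]3C(=O)C=C(C)[C@@H]2[C@]31C | intermediate
25 | (1R,2R,3R,5R,7S,8R)-3-hydroxy-2,6,6,9-tetramethyl-11-oxotricyclo[5.4.0.0^{2,8}]undec-9-en-5-yl (2S,3R)-2,3-dimethyloxirane-2-carboxylate | O[C@@H]1C[C@@H](OC(=O)[C@@]2(C)O[C@@H]2C)C(C)(C)[C@@H]2[C@H]3C(=O)C=C(C)[C@@H]2[C@]31C | intermediate
26 | angelic acid, (2Z)-2-methylbut-2-enoic acid | C/C=C(/C)C(O)=O | starting material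
27 | (1R,2R,3R,5R,7S,8R)-5-{[(2S,3R)-2,3-dimethyloxirane-2-carbonyl]oxy}-2,6,6,9-tetramethyl-11-oxotricyclo[5.4.0.0^{2,8}]undec-9-en-3-yl (2Z)-2-methylbut-2-enoate | C/C=C(/C)C(=O)O[C@@H]1C[C@@H](OC(=O)[C@@]2(C)O[C@@H]2C)C(C)(C)[C@@H]2[C@H]3C(=O)C=C(C)[C@@H]2[C@]31C | target

**Step count and risks**

Total step count: 17. Longest linear sequence: 15 steps (steps 1–8 and 11–17; steps 9–10 make the epoxy acid).

Steps most likely to fail:

Step 7 (proposed new method). The enol silane may not survive the hot amine hydrochloride stage, or the titanium stage may give retro-aldol or no closure. In addition, facial selection in the cycloaddition rests on an untested allylic-strain model and could be low or reversed. The fallback uses known reactions only, sets out from 10 and comes back at 15. The acid chloride is formed and cyclised with Et3N in toluene at 110 °C as above, but the mixture is worked up and the bicyclic ketone 13 is isolated, where diastereomers from the two alkene faces can be separated. NBS in THF at −78 °C converts the enol silane regiospecifically into the tertiary α-bromo ketone (1R,5S,7S)-7-[(1R)-4-bromo-4-methyl-3-oxo-1-(triethylsilyloxy)pentyl]-7-methyl-2-methylidenebicyclo[3.1.1]heptan-6-one F1. SmI2 (2.2 equiv) in THF at −78 °C under high dilution (intramolecular samarium Reformatsky reaction, established for medium-ring β-hydroxy ketones) then forms C6–C7 and gives 14, and AcOH–THF–H2O gives 15.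

Step 14. Stannyl radical attack on the oxalate carbonyl may be slow, so that reversible stannyl addition to the alkene opens the cyclobutane through a cyclobutylcarbinyl radical; the oxalylation of the hindered tertiary alcohol in step 12 may also stall. The fallback sets out from 20 and comes back at 23. It changes the activation from acyl transfer to alkoxide capture and deoxygenates before the alkene is moved. KN(SiMe3)2, CS2, then MeI in THF at −78 °C give the S-methyl xanthate (1S,2S,3R,5R,7S,8R)-3-acetoxy-2,6,6-trimethyl-9-methylidene-7-{[(methylsulfanyl)carbonothioyl]oxy}tricyclo[5.4.0.0^{2,8}]undecan-5-yl (2S,3R)-2,3-dimethyloxirane-2-carboxylate F2, which cannot undergo Chugaev elimination for lack of an accessible β-hydrogen. Bu3SnH/AIBN (Barton–McCombie; the thiocarbonyl traps stannyl radicals far faster than an alkene does) gives (1R,2S,3R,5R,7R,8R)-3-acetoxy-2,6,6-trimethyl-9-methylidenetricyclo[5.4.0.0^{2,8}]undecan-5-yl (2S,3R)-2,3-dimethyloxirane-2-carboxylate F3, and RuHCl(CO)(PPh3)3 in toluene at 80 °C then moves the alkene to give 23.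

Step 17. The angeloyl unit may isomerise from Z to E (to the tiglate) during activation, or acylation of the neopentyl-type C3–OH may be sluggish. The fallback sets out from 25 and comes back at 27, and builds the Z alkene on the ester instead of transferring it. 25 is esterified with 2-[bis(2,2,2-trifluoroethoxy)phosphoryl]propanoic acid (DCC, DMAP, CH2Cl2) to give (1R,2R,3R,5R,7S,8R)-5-{[(2S,3R)-2,3-dimethyloxirane-2-carbonyl]oxy}-2,6,6,9-tetramethyl-11-oxotricyclo[5.4.0.0^{2,8}]undec-9-en-3-yl 2-[bis(2,2,2-trifluoroethoxy)phosphoryl]propanoate F4 (both epimers at the phosphonate-bearing carbon). Still–Gennari olefination with KN(SiMe3)2, 18-crown-6 and acetaldehyde in THF at −78 °C should then give the (Z)-2-methylbut-2-enoate 27.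

Further compounds

F1 | step 7 | (1R,5S,7S)-7-[(1R)-4-bromo-4-methyl-3-oxo-1-(triethylsilyloxy)pentyl]-7-methyl-2-methylidenebicyclo[3.1.1]heptan-6-one | CC(C)(Br)C(=O)C[C@@H](O[Si](CC)(CC)CC)[C@@]1(C)[C@@H]2CCC(=C)[C@H]1C2=O
F2 | step 14 | (1S,2S,3R,5R,7S,8R)-3-acetoxy-2,6,6-trimethyl-9-methylidene-7-{[(methylsulfanyl)carbonothioyl]oxy}tricyclo[5.4.0.0^{2,8}]undecan-5-yl (2S,3R)-2,3-dimethyloxirane-2-carboxylate | CC(=O)O[C@@H]1C[C@@H](OC(=O)[C@@]2(C)O[C@@H]2C)C(C)(C)[C@]2(OC(=S)SC)[C@H]3CCC(=C)[C@@H]2[C@]31C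
F3 | step 14 | (1R,2S,3R,5R,7R,8R)-3-acetoxy-2,6,6-trimethyl-9-methylidenetricyclo[5.4.0.0^{2,8}]undecan-5-yl (2S,3R)-2,3-dimethyloxirane-2-carboxylate | CC(=O)O[C@@H]1C[C@@H](OC(=O)[C@@]2(C)O[C@@H]2C)C(C)(C)[C@@H]2[C@H]3CCC(=C)[C@@H]2[C@]31C
F4 | step 17 | (1R,2R,3R,5R,7S,8R)-5-{[(2S,3R)-2,3-dimethyloxirane-2-carbonyl]oxy}-2,6,6,9-tetramethyl-11-oxotricyclo[5.4.0.0^{2,8}]undec-9-en-3-yl 2-[bis(2,2,2-trifluoroethoxy)phosphoryl]propanoate (both epimers at the phosphonate-bearing carbon) | CC(C(=O)O[C@@H]1C[C@@H](OC(=O)[C@@]2(C)O[C@@H]2C)C(C)(C)[C@@H]2[C@H]3C(=O)C=C(C)[C@@H]2[C@]31C)P(=O)(OCC(F)(F)F)OCC(F)(F)F
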